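Time is what I count in this flask, rung by rung, from the shortest span to the longest.

| flask | substrate | partner | free catalyst | remark |
|---|---|---|---|---|
| alpha | 0.80 M | 0.64 M | 49 mM | the very flask that is asked about, followed so far |
| flask | 0.80 M | 0.640 M | 49 mM |  |

alpha run (percent of the substrate charged)

| time / d | product / % | substrate / % |
|---|---|---|
| 0.625 | 58.5 | 39.2 |
| 1.25 | 78.8 | 21.5 |
| 1.67 | 80.5 | 20.2 |
| 2.50 | 80.1 | 19.8 |

(each reading ± 0.5 percentage points)

- the numbers in the tables scatter with a standard deviation of 0.5 percentage points
- no earlier run changes the charge of partner; that part of a forecast is a guess

* apparent order in partner when 50% of the substrate are converted (percent change of the rate of making product for one percent more partner charged)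
* factor on the rate of making product when 50% of the substrate are converted if partner is charged twice over

Product passes the mark of 50% before the first reading, which stands at 58.5%. So I take the average rate up to that reading as my rate near the mark:

rate = 0.749 M d⁻¹

The first rung is one catalyst round (the turnover time), the charge of catalyst over that rate:

round = 0.0654 d

The next rung is the partner's lifetime at the mark, the partner left there over the rate there:

[partner] left = 0.240 M

lifetime = 0.321 d

That lifetime is 4.91 rounds, so the forms of the catalyst have time to follow the partner as it falls.

The longest rung is the run itself. At 1.67 d, which is longer than the lifetime, product reads 80.5%, and the charges allow 80.0%. The partner is therefore the limiting reagent, and substrate stays near 19.8%.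

My reckoning gives these times and no order. The forecast gives an order of 0.2 and a factor of 1.06 on doubling, on the ground that the rate “barely falls as partner runs down”.

The flask gives an order of 1.0 and a factor of 1.35.

    substrate + free catalyst ⇌ idle complex, settled at all times (K = 0.682 M⁻¹)
    2 free catalyst ⇌ resting dimer, settled at all times (K = 20.4 M⁻¹)
    catalyst intermediate B → free catalyst + product (k = 7.28 × 10⁻⁴ s⁻¹)
    partner + free catalyst → catalyst intermediate A (k = 0.00321 M⁻¹ s⁻¹)
    substrate + catalyst intermediate A → catalyst intermediate B (k = 7.81 × 10⁻⁴ M⁻¹ s⁻¹)

My lifetime of 0.321 d rests on an averaged rate; on the flask's rate at the mark, 0.623 M d⁻¹, the partner's lifetime there is 0.385 d. At a substrate conversion of 0.7, reached at 0.834 d, the partner left falls to 0.0800 M, a third of that at the mark, and the rate is 0.49 of the rate at the mark, so the partner's lifetime at that conversion is 0.265 d.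

(All runs are calculated for an exercise.)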